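**Assumptions (one line):** All starting materials are taken as commercial (mono‑tert‑butyl succinate, (R)‑4‑benzyloxazolidin‑2‑one, 4‑benzyloxy‑3‑methoxybenzaldehyde, 4‑benzyloxy‑3‑methoxybenzyl chloride). The target is the (2R,3S,4R)-oxolane, i.e. 8'‑hydroxylariciresinol‑type, with C2‑aryl trans to C3‑CH2OH, benzyl cis to CH2OH, and OH cis to the C2 aryl.

## Retrosynthetic overview
1. The target comes from hydrogenolysis of a bis‑O‑benzyl tetrahydrofuran. That ring is formed last, by acid‑mediated benzylic etherification of a tetrol (C2 ends up trans to C3 by thermodynamic control).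
2. The tetrol comes from LiAlH4 reduction of an α‑hydroxy‑α‑benzyl γ‑aryl‑paraconic acid. The tertiary OH is set by Davis hydroxylation of the lactone enolate, anti to the C3 carboxylate.
3. The γ‑lactone ring forms first, by lactonization of an Evans syn‑aldol product. The auxiliary sets the only stereocentre that must survive to the end (C3).
4. Ring order: γ‑lactone (step 4), then THF (step 8).

## Route

**Step 1**
Reactants: 1 (mono‑tert‑butyl succinate), 2 ((R)‑4‑benzyloxazolidin‑2‑one)
Product: 3 (tert‑butyl 4‑[(4R)‑4‑benzyl‑2‑oxo‑oxazolidin‑3‑yl]‑4‑oxobutanoate)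
Conditions: PivCl, Et3N, THF, −20 °C; then 2, LiCl, rt
Reagents that add atoms: none
Why: Mixed‑anhydride N‑acylation gives the succinyl imide. The (R) auxiliary is chosen so that the aldol in step 2 places C3 in the configuration the target needs.

**Step 2**
Reactants: 3, 4 (4‑benzyloxy‑3‑methoxybenzaldehyde)
Product: 5 (tert‑butyl (3R,4R)‑3‑{[(4R)‑4‑benzyl‑2‑oxo‑oxazolidin‑3‑yl]carbonyl}‑4‑[4‑(benzyloxy)‑3‑methoxyphenyl]‑4‑hydroxybutanoate)
Conditions: Bu2BOTf, Et3N, CH2Cl2, −78 → 0 °C; add 4; oxidative work‑up (H2O2, pH 7 buffer, MeOH)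
Reagents that add atoms: none (boron is removed in the work‑up)
Why: An Evans syn‑aldol through the Z‑boron enolate sets C3 (R) and C4 (R) together. The syn adduct later closes to the trans‑lactone.

**Step 3**
Reactants: 5
Product: 6 ((2R,3R)‑2‑[2‑(tert‑butoxy)‑2‑oxoethyl]‑3‑[4‑(benzyloxy)‑3‑methoxyphenyl]‑3‑hydroxypropanoic acid)
Conditions: LiOH, 30% H2O2, THF/H2O 3:1, 0 °C; then Na2SO3
Reagents that add atoms: water/hydroxide (LiOH, [Li+].[OH-]; the acid OH comes from this, with H2O2 as the peroxide carrier)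
Why: Hydroperoxide attacks the imide exocyclic carbonyl selectively (LiOOH auxiliary cleavage). This frees the acid, leaves the tBu ester intact, and recovers 2.

**Step 4**
Reactants: 6
Product: 7 ((2R,3R)‑2‑[4‑(benzyloxy)‑3‑methoxyphenyl]‑5‑oxooxolane‑3‑carboxylic acid, trans)
Conditions: TFA, CH2Cl2 (1:4), 0 °C → rt
Reagents that add atoms: none (TFA is the acid; isobutene and water are lost)
Why: TFA removes the tBu group, and the benzylic OH closes onto the new acid to give the γ‑lactone (a trans‑paraconic acid). The C3 stereocentre is not touched.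

**Step 5**
Reactants: 7, 8 (4‑(benzyloxy)‑3‑methoxybenzyl chloride)
Product: 9 ((2R,3R,4R)‑4‑[4‑(benzyloxy)‑3‑methoxybenzyl]‑2‑[4‑(benzyloxy)‑3‑methoxyphenyl]‑5‑oxooxolane‑3‑carboxylic acid)
Conditions: LDA (2.4 equiv), THF/DMPU, −78 °C; then 8, cat. NaI, −78 → −20 °C
Reagents that add atoms: none beyond reactant 8 (it supplies the benzyl group; LDA and DMPU add nothing)
Why: The carboxylate protects the acid position, so the lactone α‑enolate is alkylated (dianion alkylation) trans to the C3 carboxylate. C4 is re‑set in step 6, so its selectivity here is not critical.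

**Step 6**
Reactants: 9, 10 ((±)‑2‑(phenylsulfonyl)‑3‑phenyloxaziridine, Davis oxaziridine)
Product: 11 ((2R,3S,4R)‑4‑benzyl‑4‑hydroxy‑2,4‑diaryl‑5‑oxooxolane‑3‑carboxylic acid, bis‑O‑benzyl)
Conditions: LDA (2.4 equiv), THF, −78 °C; then 10 (1.3 equiv), −78 °C; NH4Cl
Reagents that add atoms: 10, O=S(=O)(c1ccccc1)N1OC1c1ccccc1 (delivers the OH oxygen)
Why: Davis hydroxylation of the tertiary lactone enolate occurs on the face anti to the adjacent C3 carboxylate. The OH ends up trans to C3 and the benzyl cis, which is the target's C4 (R) configuration.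

**Step 7**
Reactants: 11
Product: 12 ((2S,3R)‑3‑[4‑(benzyloxy)‑3‑methoxybenzyl]‑2‑[(R)‑[4‑(benzyloxy)‑3‑methoxyphenyl](hydroxy)methyl]butane‑1,3,4‑triol)
Conditions: LiAlH4 (6 equiv), THF, 0 °C → reflux; Rochelle salt work‑up
Reagents that add atoms: none (hydride adds H only)
Why: LiAlH4 reduces both the carboxylate and the α‑hydroxy lactone to primary alcohols, giving the open tetrol. The benzyl ethers and the existing stereocentres are untouched.

**Step 8**
Reactants: 12
Product: 13 (bis‑O‑benzyl target, (2R,3S,4R)‑oxolane)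
Conditions: p‑TsOH·H2O (10 mol %), CH2Cl2, 0 °C → rt
Reagents that add atoms: none (intramolecular; water is lost)
Why: Acid‑catalysed dehydrative cyclization, a 5‑exo capture of the electron‑rich benzylic cation by the CH2OH on the tertiary carbinol carbon. It is reversible at C2 and gives the thermodynamically preferred 2,3‑trans THF (aryl trans to CH2OH, cis to the small OH).

**Step 9**
Reactants: 13
Product: 14 (target)
Conditions: H2 (1 atm), 10% Pd/C, EtOAc/EtOH, rt
Reagents that add atoms: none
Why: Hydrogenolysis removes both phenolic benzyl ethers (debenzylation). The THF, tertiary alcohol and primary alcohol are untouched, and no stereocentre changes.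

## Compound list
1 | mono‑tert‑butyl succinate | CC(C)(C)OC(=O)CCC(=O)O | starting material
2 | (R)‑4‑benzyloxazolidin‑2‑one | O=C1N[C@H](Cc2ccccc2)CO1 | starting material
3 | N‑(4‑tert‑butoxy‑4‑oxobutanoyl)‑(R)‑4‑benzyloxazolidinone | CC(C)(C)OC(=O)CCC(=O)N1C(=O)OC[C@H]1Cc2ccccc2 | intermediate
4 | 4‑benzyloxy‑3‑methoxybenzaldehyde | COc1cc(C=O)ccc1OCc2ccccc2 | starting material
5 | Evans syn‑aldol adduct | CC(C)(C)OC(=O)C[C@H]([C@@H](O)c1ccc(OCc2ccccc2)c(OC)c1)C(=O)N3C(=O)OC[C@H]3Cc4ccccc4 | intermediate
6 | β‑hydroxy acid, tBu ester | CC(C)(C)OC(=O)C[C@H]([C@@H](O)c1ccc(OCc2ccccc2)c(OC)c1)C(=O)O | intermediate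
7 | trans‑γ‑aryl paraconic acid | O=C(O)[C@@H]1CC(=O)O[C@H]1c2ccc(OCc3ccccc3)c(OC)c2 | intermediate
8 | 4‑benzyloxy‑3‑methoxybenzyl chloride | COc1cc(CCl)ccc1OCc2ccccc2 | starting material
9 | α‑benzyl paraconic acid | O=C(O)[C@@H]1[C@@H](Cc2ccc(OCc3ccccc3)c(OC)c2)C(=O)O[C@H]1c4ccc(OCc5ccccc5)c(OC)c4 | intermediate
10 | Davis oxaziridine (racemic) | O=S(=O)(c1ccccc1)N2OC2c3ccccc3 | starting material (reagent)
11 | α‑hydroxy‑α‑benzyl paraconic acid | O=C(O)[C@@H]1[C@](O)(Cc2ccc(OCc3ccccc3)c(OC)c2)C(=O)O[C@H]1c4ccc(OCc5ccccc5)c(OC)c4 | intermediate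
12 | bis‑O‑benzyl tetrol | OC[C@@H]([C@@H](O)c1ccc(OCc2ccccc2)c(OC)c1)[C@](O)(Cc3ccc(OCc4ccccc4)c(OC)c3)CO | intermediate
13 | bis‑O‑benzyl THF | COc1cc(C[C@]2(O)CO[C@@H](c3ccc(OCc4ccccc4)c(OC)c3)[C@@H]2CO)ccc1OCc5ccccc5 | intermediate
14 | (3R,4S,5R)‑5‑(4‑hydroxy‑3‑methoxyphenyl)‑3‑[(4‑hydroxy‑3‑methoxyphenyl)methyl]‑4‑(hydroxymethyl)oxolan‑3‑ol | COc1cc(C[C@]2(O)CO[C@@H](c3ccc(O)c(OC)c3)[C@@H]2CO)ccc1O | target

## Summary
Total steps: 9. Longest linear sequence: 9 (steps 1 to 9).

Three steps most likely to fail: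
1. **Step 6 (hydroxylation selectivity).** The β‑carboxylate and the γ‑aryl group both bias the enolate faces, and the γ‑aryl sits on the face the oxidant must use.
   - Fallback: change the C4 strategy. Make the α‑arylidene lactone by aldol condensation, epoxidise it (DMDO), then hydrogenolyse the benzylic epoxide C–O. The facial bias then comes from epoxidation and can be tuned through the C3 substituent.
2. **Step 8 (cyclization).** The benzylic cation is γ to the tertiary OH, so retro‑Prins fragmentation or loss of the C2 configuration is possible.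
   - Fallback: keep the C2–O bond throughout. Reduce the acid of 11 (BH3·SMe2), protect the primary OH, convert the lactone to the lactol (DIBAL), and deoxygenate with Et3SiH/BF3 so the C7–O bond is never ionised.
3. **Step 5 (dianion alkylation).** Enolization could compete at the carboxylate‑adjacent CH, or the dianion could ring‑open.
   - Fallback: reduce the acid to CH2OTBDPS (BH3·SMe2, then TBDPSCl) first. Then alkylate the neutral lactone with LiHMDS, or install the aryl‑CH2 unit by aldol condensation of the lactone with 4 followed by conjugate reduction.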